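Readings and results come from a simulation from invented constants, and the scatter is random.

The epsilon run, with 0.42 M of scavenger, still held 18.8% of its starting material at 20.0 min. The beta run, with 1.4 M and the other charges equal, held 5.2%.

the same everywhere: starting material 0.52 M; coupling partner 0.572 M

| flask | scavenger | protic impurity | remark | time |
|---|---|---|---|---|
| epsilon | 0.42 M | 0.026 M | run made earlier |  |
| beta | 1.4 M | 0.026 M | run made earlier |  |
| midnight | 0.520 M | 0.0260 M |  | 20 min |
| spring | 1.00 M | 0.0260 M |  | 20 min |
| dusk | 2.10 M | 0.0260 M |  | 20 min |

| run | time / min | starting material / % | product / % |
|---|---|---|---|
| epsilon | 1.50 | 46.5 | 37.1 |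
| epsilon | 4.00 | 36.2 | 54.3 |
| epsilon | 8.00 | 27.4 | 64.3 |
| epsilon | 20.0 | 18.8 | 76.7 |
| beta | 2.50 | 41.0 | 51.7 |
| beta | 8.00 | 17.6 | 77.0 |
| beta | 12.0 | 11.6 | 83.4 |
| beta | 20.0 | 5.2 | 89.9 |

(each reading ± 0.5 percentage points)

* part of the starting material that has reacted at the end, midnight
* part of the starting material that has reacted at the end, spring
* part of the starting material that has reacted at the end, dusk
* what raising the concentration of scavenger from its lowest to its highest value here does to the part of the starting material that has reacted (changes below 5 percentage points count as none) (no change / it rises / it falls)

- what is said of released group includes idle adduct and crystals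
- crystals is a solid; its amount is given per volume of the solution
- the earlier runs were read with a standard deviation of 0.5 percentage points
- reactions considered so far: starting material + coupling partner <-> product + released group; starting material + released group <-> idle adduct; scavenger + released group -> scavenged by-product; crystals <-> released group; starting material + protic impurity -> quenched substrate

I set two amounts against each other. The first is the released group the listed flasks can make. At 20.0 min the beta readings leave 4.90% of the starting material unaccounted for, close to the 5.00% the protic impurity can quench, so I subtracted the impurity. The coupling partner, at 0.572 M, is more than the remainder: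

released group possible = 0.494 M

The second amount is the scavenger charged. Their ratio I called the scavenger load, released group possible per scavenger charged; above one, the scavenger is short of stoichiometric. It came to:

epsilon 1.18, beta 0.353, midnight 0.950, spring 0.494, dusk 0.235

I drew a straight line through the two runs, reacted part against load, at the same time. The load of dusk lies below that of beta, so its value is an extrapolation:

slope = 0.165 per unit of load

midnight 84.9%, spring 92.5%, dusk 96.7%

The forecast gave 86.5%, 93% and 96.3%, and said it rises. That is above my line at midnight and spring and below it at dusk. Of the epsilon run it said: “Released group then survives and drives the reverse reaction.”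

The flasks gave 85.9%, 92.8% and 94.8%: it rises, by 8.9 percentage points.

    starting material + coupling partner ⇌ product + released group (K = 0.370, k = 0.890 M⁻¹ min⁻¹)
    starting material + released group ⇌ idle adduct, settled at all times (K = 5.30 M⁻¹)
    scavenger + released group → scavenged by-product (k = 4.30 M⁻¹ min⁻¹)
    crystals ⇌ released group, rate k4*(cs4 - [released group]) while solid is left; crystals form when [released group] > cs4 (solubility = 0.380 M, k = 12.0 min⁻¹)
    starting material + protic impurity → quenched substrate (k = 2.30 M⁻¹ min⁻¹)

Midnight, at load 0.950, stood at 85.9% against my 84.9%, and its remaining scavenger, 0.112 M, exceeded its remaining starting material, 0.0731 M. In the neighbour of midnight with 0.23 M of coupling partner, that partner is the limiting reagent. The load there is 0.442, and that partner together with the protic impurity matches 49.2% of the starting material. That neighbour gave 48.5%, with 43.2% product and 2.26% of its coupling partner left.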